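In the north-east run, 27.4% of the charged starting material stands as target at 16 min. Call this the end share Y, target at that time over starting material charged: it is the chance that one charged molecule has become target by then.

| flask | starting material | coupling partner | target | time |
|---|---|---|---|---|
| north-east | 100 mM | 300 mM |  |  |
| north | 100 mM | 300 mM | 50.0 mM |  |
| east | 200 mM | 300 mM |  |  |
| north-west | 100 mM | 450 mM |  |  |
| west | 350 mM | 300 mM |  | 16 min |

| north-east run: time / min | north-east run: [target] / mM | north run: time / min | north run: [target] / mM | east run: time / min | east run: [target] / mM | north-west run: time / min | north-west run: [target] / mM |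
|---|---|---|---|---|---|---|---|
| 3.2 | 6.9 | 3.2 | 57.7 | 3.2 | 12.3 | 3.2 | 10.1 |
| 6.4 | 16.5 | 6.4 | 67.5 | 6.4 | 27.8 | 6.4 | 22.2 |
| 9.6 | 23.2 | 9.6 | 73.8 | 9.6 | 40.6 | 9.6 | 29.6 |
| 13 | 26.8 | 13 | 77.2 | 13 | 48.6 | 13 | 33.1 |
| 16 | 27.4 | 16 | 77.8 | 16 | 52.4 | 16 | 34.3 |

(each reading ± 0.3 mM)

- apparent order in [coupling partner] of the starting rate, round the charge of the north-east run (the rate where two percent of its starting material have turned into target)
- apparent order in [starting material] of the starting rate, round the charge of the north-east run (the rate where two percent of its starting material have turned into target) (one fixed amount of target, the same in the runs compared)
- target in the west run at 16 min, as a share of the starting material charged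

- Overall: starting material + coupling partner -> target.
- Constant volume, constant temperature.
- A reading of a species includes what of it is bound.
- "The second partner" is coupling partner.
- An order is taken over about fifteen percent of the charge, up and down.

Now draw the north-east curve. It opens at 2.16 mM min⁻¹ and then steepens to 3.00 mM min⁻¹. The knee comes after 9.6 min: the slope falls to 1.06 mM min⁻¹, and over the last interval to 0.200 mM min⁻¹. So watch the last two readings, where the curve levels off near 27.4 mM. Starting material is the limiting reagent here, yet 72.6 mM of its charge does not stand as target at that time.

Next ask how Y moves between runs. Net of its added target, the north run gives 27.8%, which differs from the north-east share by about the scatter of the readings. More coupling partner, in the north-west run, raises Y to 34.3%, as if the partner competed at a fork with a path that does not need it. Doubling the starting material, in the east run, lowers Y to 26.2%. My own reckoning carries that straight-line fall on to the west charge and gives 24.4%.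

The forecast gives 0.72 and 0.62 for the orders and 24% for the west run, saying “Scaling to 350 mM gives about 85 mM”.

The flask gives 0.55 in coupling partner, 0.44 in starting material, and 23.4% for the west run, lower than my line and 4 percentage points below the north-east Y.

    starting material → intermediate (0.3030 min⁻¹)
    intermediate + coupling partner → target (0.9720 L mol⁻¹ min⁻¹)
    intermediate → side product (0.3348 min⁻¹)
    2 starting material ⇌ idle substrate dimer, settled at all times (27.80 L mol⁻¹)
    starting material → decomposed substrate (0.1764 min⁻¹)

The order in starting material stands at 0.44 because pairs of starting material are tied up as idle substrate dimer: the same north-east charge without that tying up gives 0.67. Y can be read on such a run too. The west run, repeated without the dimer, ends at a share of 26.5%, close to the north-east Y of 27.4%.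

The readings were computed with constants of no real substance.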